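**Frozen rate.** Per minute, the elm run, a closed flask, converts a nearly steady share of its charge: between 5.00 min and 25.0 min, product climbs from 15 % to 73 %, a reading of 0.0290 min⁻¹ as a fraction of the charge. Within the scatter, this stretch reads as close to zero-order. Freezing that plateau rate gives the clearing time, the whole charge divided by the plateau rate: 34.5 min.

| flask | starting material | protic impurity | enzyme | remark | time |
|---|---|---|---|---|---|
| elm | 20 mM | 1 mM | 0.01 mol% | run made earlier |  |
| maple | 20 mM | 0.50 mM | 0.01 mol% | run made earlier |  |
| west | 20 mM (fed, over 40.0 min) | 1.00 mM | 0.01 mol% | a stirred flask in which starting material is dosed at a steady rate over 40.0 min without added volume, worked up at 50 min | 50 min |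
| north | 20 mM | 1.00 mM | 0.01 mol% | everything together in a closed stirred flask, run for 50 min | 50 min |
| south-east | 20 mM | 1.00 mM | 0.01 mol% | one stirred flow tank at steady state, fed with the mixture as stated, mean residence time 50 min |  |

| run | time / min | product / % | starting material / % |
|---|---|---|---|
| elm | 5.00 | 15 | 83 |
| elm | 10.0 | 33 | 68 |
| elm | 15.0 | 46 | 51 |
| elm | 20.0 | 62 | 37 |
| elm | 25.0 | 73 | 25 |
| elm | 30.0 | 80 | 17 |
| maple | 0.417 | 2 | 98 |
| maple | 0.667 | 2 | 100 |
| maple | 1.00 | 1 | 97 |
| maple | 2.00 | 4 | 96 |
| maple | 3.00 | 8 | 91 |
| maple | 5.00 | 12 | 82 |

(standard deviation of a reading: 1.5 percentage points)

- the stated concentrations are those of everything mixed, before any reaction; amounts are the same in each set-up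
- the feed brings no volume worth counting
- the earlier runs were made in a closed, stirred flask

- order of the set-ups by the amount of product at the outlet or at the end, in percent of the starting material put in, highest first (west / north / south-east)
- amount of product at the outlet or at the end, in percent of the starting material put in, west
- amount of product at the outlet or at the end, in percent of the starting material put in, north
- amount of product at the outlet or at the end, in percent of the starting material put in, south-east

**Order reversed.** The opposite order, south-east first and north last, asks for a rate that rises as [starting material] falls, since the south-east tank stands at its outlet level while north starts from the full charge. Elm reads the reverse: between 25.0 min and 30.0 min its product readings give a rate of 0.0140 min⁻¹, about half the plateau rate and so slower than it. North has the charges of elm, and its run of 50 min exceeds the clearing time by 15.5 min, the margin left for the slow tail. The west feed, 0.0250 min⁻¹, lies below the plateau rate but above the late rate, so my reckoning expects a stock of starting material in west and places west second. For south-east, residence time times late rate gives 70.0 %, a rough figure from two scattered readings, beneath the forecast's figure.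

**The forecast.** The forecast gives north > west > south-east, with west 86 % (80 % to 91 %), north 96 % (91 % to 99 %) and south-east 81 % (75 % to 86 %), on this ground: “the curves only bend late, so this looks like saturation kinetics”.

**Flask result.** The order is north > west > south-east, with west 84.0 %, north 94.2 % and south-east 79.0 %, each inside the forecast's range.

    starting material + enzyme → product + enzyme, rate k1*[starting material]*[enzyme]/(1 + ([starting material]/Km1) + ([starting material]/Ksi1)^2) (27.0 mM, 17.0 mM, k = 5200 M⁻¹ s⁻¹)
    2 enzyme ⇌ resting dimer, settled at all times (K = 8.60 × 10⁶ M⁻¹)
    starting material + protic impurity → quenched substrate (k = 0.0430 M⁻¹ s⁻¹)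

**Earlier reading.** Dividing time by the clearing time places 72.5 % product in north at 25.0 min, and north holds 71.1 %. The neighbouring flask is north read at 12 min, with amounts and temperature held. The same division gives 34.8 %, and that flask holds 37.5 % product, with 61 % of the starting material still there.

The data were generated by integration with made-up constants.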